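# Proposed synthesis of 2-hydroxy-6-(12-phenyldodecyl)benzoic acid by ring-closing metathesis and late aromatization

## Structural features

The target is a 6-alkylsalicylic acid. Ring A is a benzene ring with a carboxyl group at C1, a phenolic hydroxyl at C2 and, at C6, an unbranched chain of twelve methylene groups that ends in an unsubstituted phenyl ring (ring B). The two rings are joined only through this saturated tether, so ring B and the chain are spectators and all the chemistry lies in ring A. The target has no stereocentre and no double-bond geometry, so any stereocentre made on the way is temporary. The fragile elements are the salicylic acid unit, which can lose its carboxyl group on strong heating or in hot acid, and the carboxyl carbon itself, which is flanked by two ortho substituents and reacts slowly in ester formation or hydrolysis. The real difficulty is regiochemical: three different substituents must sit on three neighbouring ring carbons with the carboxyl in the middle, a pattern that direct substitution of a phenol or an alkylbenzene does not deliver. The long lipophilic chain adds a practical problem, because most intermediates are waxy and differ little in polarity. C3, C4 and C5 of ring A carry only hydrogen; the key step forms the C4–C5 bond by ring-closing metathesis between an allyl ketone and a vinyl group, after the C1/C2/C6 triad has been assembled on an open chain.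

## Logic of the disconnections

17 ⇒ 16. The acyl C–OH bond of 17 is traced back to the acyl C–OMe bond of 16. The cut is placed here because the ester is the form in which the carboxyl carbon is introduced and carried. Nothing is gained in skeleton; the gain is a neutral, chromatographable intermediate. The demand on the forward step is cleavage of a doubly ortho-flanked ester without decarboxylation.

16 ⇒ 15. No skeletal bond is cut; the C3–H and C6–H bonds are restored, so the arene becomes a cyclohexenone whose enol is a 1,4-cyclohexadiene. This turns the regiochemical problem of a trisubstituted arene into the connectivity of an aliphatic ring. The forward step must remove exactly one molecule of hydrogen and leave the benzylic and chain CH2 groups untouched.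

15 ⇒ 14. The ring C4=C5 double bond is cut. It is the ring bond that touches none of the three substituted carbons, and its two termini become an allyl ketone and a vinyl group. The gain is the loss of the only ring of the construction: an acyclic β-keto ester remains. The forward step must close a six-membered ring from a 1,7-diene without moving the allyl double bond into conjugation.

14 ⇒ 11 + 12. The bond between the ester α-carbon and the ketone carbonyl (ring C1–C2) is cut. This is the natural enolate/acyl pairing and it separates the oxygen-bearing four-carbon arm from the chain-bearing ester. The forward step must favour C-acylation of 13 over proton transfer to or from the acidic partners.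

11 ⇒ 8 + 9. The bond between C2 and C3 of the ester (ring C1–C6) is cut as a [3,3] retron, with the C–O bond of 10 taking its place. The cut puts the chain and the ester arm on adjacent carbons in one operation and leaves the vinyl group that the metathesis needs. The gain is an unbranched allylic alcohol. The forward step needs a primary allylic alcohol with the chain on the distal alkene carbon.

8 ⇒ 7. The alkene is traced back to the alkyne; no skeletal bond is cut. The reason is that the alkyne can be built by acetylide alkylation. The forward step is a hydroxyl-directed trans reduction that must stop at the alkene.

7 ⇒ 4 + 5. The propargylic C–C bond between C3 and C4 is cut. The polar pairing of an alkynyl carbanion (6) with a primary bromide is reliable and splits the molecule into a three-carbon alcohol and the chain. The forward step must achieve C-alkylation in the presence of the alkoxide.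

4 ⇒ 1 + 2. The bond between ring B and the first chain carbon is cut. Both pieces are then bulk chemicals, joined through 3. The forward step must substitute only one of the two identical bromides of 2.

## Other disconnections considered

Alternative 1: The cut takes ring A as a purchased arene and severs two exocyclic bonds together, C6–C1' to the chain and C1–carboxyl carbon.
- Forward key step: 3-fluoroanisole A1 would be lithiated between fluorine and methoxy and lose fluoride to give 3-methoxybenzyne A2. 12-Phenyldodecyllithium A3, obtainable from 4 by halogen–lithium exchange, would add at the aryne carbon remote from the methoxy group. The aryllithium left next to the methoxy group would be carboxylated to 2-methoxy-6-(12-phenyldodecyl)benzoic acid A4, and ether cleavage of A4 would give 17.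
- In its favour: the contiguous triad is set in one flask on an existing ring. The sense of addition follows from inductive stabilization of the carbanion next to the methoxy group. The carboxyl arrives as the free acid, so no flanked ester has to be hydrolysed.
- Where it is equal or better: on the ester-hydrolysis point and on step economy (about four steps from 1 and 2 against eight) Alternative 1 is better than the chosen plan. On regiochemical certainty it is its equal.
- Against it here: two organolithium roles must be filled in one pot. If A3 acts as base and nucleophile, half of the chain reagent is spent on deprotonation; if a separate base is used, it may compete for A2. The product aryllithium can add to further A2, and protonation before carboxylation would give the arene without the carboxyl. Pyrophoric reagents, cryogenic control and a final Lewis-acid demethylation are needed.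
- Comparison: mechanistically it is a stoichiometric polar cascade that depends on order of addition, whereas the chosen plan closes the ring catalytically under neutral conditions. Structurally both give the same unambiguous 1,2,3-pattern.

Alternative 2: The cut is the ring C1–C6 bond, traced back to an open-chain, polyketide-like ester.
- Forward key step: methyl 5-hydroxy-3,7-dioxo-19-phenylnonadecanoate A5 would, under mild base, add its doubly activated C2 carbanion to the C7 ketone. The cyclic aldol would lose the new tertiary hydroxyl and the C5 hydroxyl as water and enolize to methyl 2-hydroxy-6-(12-phenyldodecyl)benzoate A6. A6 is the same compound as 16 and would join the chosen route at its last step.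
- In its favour: no oxidant and no transition metal are needed, because the aromatic oxidation level is built into the chain.
- Where it is equal or better: its redox economy is better than that of the chosen plan, which needs a separate dehydrogenation. It forms one ring bond, as the chosen plan does, so the two are equal there.
- Against it here: A5 is no simpler to make than 14. A 1,3,5-oxygenated chain needs an acetoacetate-type bis-nucleophile, a differentiated chain-bearing 1,3-dielectrophile and protecting-group traffic. A5 also has competing pathways: retro-aldol cleavage of the β-hydroxy ketone, lactonization of the C5 hydroxyl onto the ester, early dehydration followed by oxa-Michael closure, and aldol closure in the other sense from C8 onto the C3 ketone.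
- Comparison: the preference for the wanted closure rests on the higher acidity of C2, not on a structural lock; in the chosen plan the ring-closing termini are fixed by connectivity. In step count the alternative would probably be no shorter (six to eight steps to A6), with less predictable intermediates.

Alternative 3: The cut removes two ring bonds, C1–C2 and C5–C6, in the cycloaddition sense.
- Forward key step: 1-methoxycyclohexa-1,3-diene A7 and methyl 15-phenylpentadec-2-ynoate A8 (from 7 by oxidation to the acid and esterification) would combine in a [4+2] cycloaddition. On further heating the bridged bicyclic adduct would expel its saturated two-carbon bridge in a retro-[4+2] step and leave methyl 2-methoxy-6-(12-phenyldodecyl)benzoate A9. Both methyl groups of A9 would then have to be removed to reach 17.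
- In its favour: it is convergent, forms two ring bonds and the aromatic ring in one operation, and needs no oxidant. The regiochemistry follows from pairing the electron-rich diene terminus remote from the methoxy group with the β-carbon of the ynoate.
- Where it is equal or better: in convergence and in step count (about six steps from 1 and 2) it is somewhat better than the chosen plan.
- Against it here: a β-alkyl ynoate is a sluggish dienophile, so temperatures well above 150 °C would be needed. At these temperatures A7 can equilibrate with its unconjugated isomer, aromatize by loss of its methoxy group or dimerize. The regiochemical bias of an internal ynoate is weaker than that of a terminal one. The end game must cleave an aryl methyl ether as well as the hindered ester.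
- Comparison: the chosen plan keeps each bond-forming event separate, runs no step above 125 °C and fixes the regiochemistry by connectivity instead of orbital bias. Alternative 3 is shorter but rests on one thermally harsh step.

Key step: step 6

Assumption: every sp3 stereocentre on the way (C3 of 11, C2/C3 of 14, C1/C6 of 15) is temporary and is carried as a racemate or diastereomer mixture, and 12 is a purchased reagent distilled directly before use.

## Route

Step 1
Reactants: 1 bromobenzene; 2 1,12-dibromododecane
Product: 4 (12-bromododecyl)benzene, via phenylmagnesium bromide 3 (not isolated)
Conditions: Mg, THF, reflux; then added to 2 (3 equiv), Li2CuCl4 (3 mol%), THF, 0 °C to rt; surplus 2 removed by vacuum distillation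
Reagents that add atoms: none
Why: Grignard formation followed by copper-catalysed Grignard–alkyl bromide cross-coupling (Kochi coupling) at a primary bromide. The threefold excess of 2 should keep the second bromide from reacting.

Step 2
Reactants: 4 (12-bromododecyl)benzene; 5 propargyl alcohol
Product: 7 15-phenylpentadec-2-yn-1-ol, via dilithiated propargyl alcohol 6 (not isolated)
Conditions: 5 (1.5 equiv), n-BuLi (3.0 equiv), THF/DMPU, −78 to 0 °C; then 4, 0 °C to rt; H2O quench
Reagents that add atoms: none
Why: Acetylide alkylation (SN2) of the propargyl alcohol dianion. The alkynyl carbanion is far more nucleophilic than the alkoxide, so C-alkylation should prevail, and DMPU speeds the substitution at the primary bromide.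

Step 3
Reactants: 7 15-phenylpentadec-2-yn-1-ol
Product: 8 (E)-15-phenylpentadec-2-en-1-ol
Conditions: LiAlH4 (2 equiv), THF, reflux; then H2O/15% aq. NaOH work-up
Reagents that add atoms: none
Why: Hydroxyl-directed trans-hydroalumination of a propargylic alcohol through a cyclic alkenylalanate, whose protonolysis gives the E-allylic alcohol. Ring B and the chain are inert to hydride.

Step 4
Reactants: 8 (E)-15-phenylpentadec-2-en-1-ol; 9 trimethyl orthoacetate
Product: 11 methyl 3-(12-phenyldodecyl)pent-4-enoate (racemic), via mixed ketene acetal 10 (not isolated)
Conditions: 9 (6 equiv), EtCO2H (0.1 equiv), neat, 110–125 °C, MeOH distilled off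
Reagents that add atoms: none
Why: Johnson–Claisen rearrangement: acid-catalysed exchange and loss of methanol give the ketene acetal, and a chair [3,3] shift joins the acetate carbon to the alkene carbon bearing the chain. The new C3 stereocentre is formed as a racemate and is erased in step 7.

Step 5
Reactants: 11 methyl 3-(12-phenyldodecyl)pent-4-enoate; 12 but-3-enoyl chloride
Product: 14 methyl 2-(but-3-enoyl)-3-(12-phenyldodecyl)pent-4-enoate (mixture of diastereomers), via lithium ester enolate 13 (not isolated)
Conditions: LiN(i-Pr)2 (1.1 equiv), THF, −78 °C; enolate cannulated into freshly distilled 12 (1.5 equiv), THF, −78 °C; AcOH quench at −78 °C, pH 7 buffer work-up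
Reagents that add atoms: none
Why: Crossed Claisen-type C-acylation of a lithium ester enolate with an acid chloride. Inverse addition into excess 12 at −78 °C should keep acyl transfer faster than proton transfer from the acidic product or from 12, and the cold buffered quench avoids migration of the β,γ-double bond. The second stereocentre forms without control and is of no consequence.

Step 6
Reactants: 14 methyl 2-(but-3-enoyl)-3-(12-phenyldodecyl)pent-4-enoate
Product: 15 methyl 2-oxo-6-(12-phenyldodecyl)cyclohex-4-ene-1-carboxylate (mixture of diastereomers)
Conditions: second-generation Grubbs catalyst RuCl2(=CHPh)(PCy3)(H2IMes) (5 mol%), 1,4-benzoquinone (10 mol%), degassed CH2Cl2 (0.01 M), 40 °C, argon sparge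
Reagents that add atoms: none
Why: Ring-closing olefin metathesis by the Chauvin mechanism: after loss of PCy3 the ruthenium benzylidene takes up one terminal alkene of 14, most likely the less encumbered allyl group, and [2+2] cycloaddition/cycloreversion through a ruthenacyclobutane releases styrene and leaves a substrate-bound alkylidene. This alkylidene adds intramolecularly to the second terminal alkene, and collapse of the new ruthenacyclobutane forms the C4=C5 double bond, closes the ring and passes on Ru=CH2, which carries the cycle with loss of ethylene. The closest known reaction type is the metathesis closure of 1,7-dienes with two monosubstituted olefins to cyclohexenes, including dienes that carry ketone and β-keto ester groups and cyclohexenones that are oxidized to phenols afterwards. The single ring closed is a six-membered carbocycle joined between the two internal alkene carbons, and its endocyclic double bond can only be cis. No stereocentre is created; C1 and C6 are carried as a diastereomer mixture, C1 equilibrates through the enol, both relative configurations can reach the ring, and both centres vanish in step 7. The step needs ring closure to beat oligomerization and to beat ruthenium-hydride migration of the allyl ketone double bond into conjugation, which would lead to ring contraction with loss of propene. Closure is entropically favoured for a six-membered ring and is secured by 0.01 M dilution and removal of ethylene; migration is held back by the hydride scavenger 1,4-benzoquinone, degassed solvent, 40 °C and a short reaction time, and the α-branched keto ester stays largely in its keto form, so little chelating enol is available to tie up the catalyst.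

Step 7
Reactants: 15 methyl 2-oxo-6-(12-phenyldodecyl)cyclohex-4-ene-1-carboxylate
Product: 16 methyl 2-hydroxy-6-(12-phenyldodecyl)benzoate
Conditions: DDQ (1.1 equiv), toluene, rt (to 50 °C if slow)
Reagents that add atoms: none
Why: Dehydrogenative aromatization: the enol of 15 is a 1,4-cyclohexadiene whose C3 and C6 hydrogens are doubly allylic, so DDQ should abstract hydride there and the cation should lose a proton to give the arene. Aromaticity and the intramolecular hydrogen bond of the salicylate drive the step. The benzylic CH2 groups of the chain are not activated enough to react with one equivalent at this temperature.

Step 8
Reactants: 16 methyl 2-hydroxy-6-(12-phenyldodecyl)benzoate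
Product: 17 2-hydroxy-6-(12-phenyldodecyl)benzoic acid
Conditions: KOH (6 equiv), DMSO/H2O 4:1, 80 °C; then 1 M HCl, 0 °C, to pH 2
Reagents that add atoms: potassium hydroxide, [K+].[OH-]
Why: Saponification (BAc2) of a doubly ortho-substituted benzoate. Poorly solvated hydroxide in aqueous DMSO should be nucleophilic enough to attack the shielded, phenoxide-deactivated carbonyl at 80 °C, well below the temperatures at which salicylates decarboxylate. Cold acidification liberates 17.

## Compound list

1 | bromobenzene | Brc1ccccc1 | starting material
2 | 1,12-dibromododecane | BrCCCCCCCCCCCCBr | starting material
3 | phenylmagnesium bromide | Br[Mg]c1ccccc1 | intermediate (not isolated)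
4 | (12-bromododecyl)benzene | BrCCCCCCCCCCCCc1ccccc1 | intermediate
5 | propargyl alcohol (prop-2-yn-1-ol) | C#CCO | starting material
6 | dilithiated propargyl alcohol (lithium 3-lithioprop-2-yn-1-olate) | [Li]C#CCO[Li] | intermediate (not isolated)
7 | 15-phenylpentadec-2-yn-1-ol | OCC#CCCCCCCCCCCCCc1ccccc1 | intermediate
8 | (E)-15-phenylpentadec-2-en-1-ol | OC/C=C/CCCCCCCCCCCCc1ccccc1 | intermediate
9 | trimethyl orthoacetate | CC(OC)(OC)OC | starting material
10 | mixed ketene acetal, 1-methoxy-1-[(E)-15-phenylpentadec-2-en-1-yloxy]ethene | C=C(OC)OC/C=C/CCCCCCCCCCCCc1ccccc1 | intermediate (not isolated)
11 | methyl 3-(12-phenyldodecyl)pent-4-enoate (racemic) | COC(=O)CC(C=C)CCCCCCCCCCCCc1ccccc1 | intermediate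
12 | but-3-enoyl chloride | C=CCC(=O)Cl | starting material
13 | lithium enolate of 11 | COC(O[Li])=CC(C=C)CCCCCCCCCCCCc1ccccc1 | intermediate (not isolated)
14 | methyl 2-(but-3-enoyl)-3-(12-phenyldodecyl)pent-4-enoate (mixture of diastereomers) | COC(=O)C(C(=O)CC=C)C(C=C)CCCCCCCCCCCCc1ccccc1 | intermediate
15 | methyl 2-oxo-6-(12-phenyldodecyl)cyclohex-4-ene-1-carboxylate (mixture of diastereomers) | COC(=O)C1C(=O)CC=CC1CCCCCCCCCCCCc1ccccc1 | intermediate
16 | methyl 2-hydroxy-6-(12-phenyldodecyl)benzoate | COC(=O)c1c(O)cccc1CCCCCCCCCCCCc1ccccc1 | intermediate
17 | 2-hydroxy-6-(12-phenyldodecyl)benzoic acid | O=C(O)c1c(O)cccc1CCCCCCCCCCCCc1ccccc1 | target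

## Step count and least certain steps

Total step count: 8. Longest linear sequence: 8 steps (1 → 4 → 7 → 8 → 11 → 14 → 15 → 16 → 17).

Step 6 (key step). The most likely failure is migration of the allyl ketone double bond into conjugation, caused by ruthenium hydride species from catalyst decomposition. Metathesis would then stall or contract the ring. A second risk is sequestration of the catalyst by the chelating enol, and a third is intermolecular metathesis if the dilution is not kept. The fallback sets out from 14 and returns at 15. The ketone of 14 would be reduced with NaBH4/CeCl3 in MeOH at −40 °C to methyl 2-(1-hydroxybut-3-en-1-yl)-3-(12-phenyldodecyl)pent-4-enoate F1, whose homoallylic alcohol can neither conjugate nor chelate as an enolate. Ring-closing metathesis of F1 with the same catalyst would give methyl 2-hydroxy-6-(12-phenyldodecyl)cyclohex-4-ene-1-carboxylate F2, and Dess–Martin oxidation of F2 would give 15.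

Step 5. The most likely failure is proton transfer in place of acyl transfer: the enolate 13 may deprotonate 12 at its doubly activated CH2 or be quenched by the acidic product. O-acylation and base-induced conjugation of the β,γ-double bond during the quench are further risks. The fallback sets out from 8 and returns at 14, bypassing step 4 as well, by forming the C2–C3 bond instead.
- 8 would be converted with methyl chloroformate (COC(=O)Cl) and pyridine into methyl (E)-15-phenylpentadec-2-en-1-yl carbonate F3.
- Methyl 3-oxohex-5-enoate F4 would be prepared in one operation from but-3-enoic acid (C=CCC(=O)O) by Masamune–Brooks homologation (carbonyldiimidazole, then MgCl2/KO2CCH2CO2Me/Et3N).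
- The sodium enolate of F4 (NaH, THF) would be allylated by F3 under [Ir(cod)Cl]2/P(OPh)3 catalysis. With alkyl-substituted allyl carbonates this catalyst directs stabilized carbon nucleophiles to the substituted terminus, which would give 14 directly.

Step 7. The most likely failure is covalent addition of the enol to the quinone, or further hydride abstraction at allylic or benzylic positions. Incomplete conversion would leave mixtures that are hard to separate for waxy compounds. The fallback sets out from 15 and returns at 16. 15 would be selenenylated at C1 with PhSeCl/pyridine (CH2Cl2, 0 °C) to methyl 2-oxo-1-(phenylselanyl)-6-(12-phenyldodecyl)cyclohex-4-ene-1-carboxylate F5. Oxidation with H2O2 would give methyl 2-oxo-1-(phenylseleninyl)-6-(12-phenyldodecyl)cyclohex-4-ene-1-carboxylate F6. F6 would undergo syn-elimination towards C6–H at room temperature and enolize to 16.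

Step 8. The most likely failure is slow attack of hydroxide at the shielded carbonyl, with partial conversion, or loss of the carboxyl group if the acidic work-up is allowed to warm. The fallback sets out from 16 and returns at 17 without a new intermediate. 16 would be heated with NaSEt in DMF at 100 °C. The thiolate attacks the ester methyl carbon, which the ortho substituents do not shield, and cold acidification of the carboxylate gives 17.

Step 1. The most likely failure is double substitution of 2 together with homocoupling of 3, followed by a difficult separation of three hydrocarbon-like products by distillation. The fallback sets out from 1 (through 3) and returns at 4. 3 (2.5 equiv, the first equivalent being spent on the hydroxyl proton) would be coupled with purchased 12-bromododecan-1-ol (OCCCCCCCCCCCCBr) under Li2CuCl4 catalysis to give 12-phenyldodecan-1-ol F7. F7 is polar and easily purified, and Appel bromination (CBr4/PPh3, CH2Cl2, 0 °C) would convert it into 4.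

## Further compounds

F1 | step 6 | methyl 2-(1-hydroxybut-3-en-1-yl)-3-(12-phenyldodecyl)pent-4-enoate | COC(=O)C(C(O)CC=C)C(C=C)CCCCCCCCCCCCc1ccccc1
F2 | step 6 | methyl 2-hydroxy-6-(12-phenyldodecyl)cyclohex-4-ene-1-carboxylate | COC(=O)C1C(O)CC=CC1CCCCCCCCCCCCc1ccccc1
F3 | step 5 | methyl (E)-15-phenylpentadec-2-en-1-yl carbonate | COC(=O)OC/C=C/CCCCCCCCCCCCc1ccccc1
F4 | step 5 | methyl 3-oxohex-5-enoate | COC(=O)CC(=O)CC=C
F5 | step 7 | methyl 2-oxo-1-(phenylselanyl)-6-(12-phenyldodecyl)cyclohex-4-ene-1-carboxylate | COC(=O)C1([Se]c2ccccc2)C(=O)CC=CC1CCCCCCCCCCCCc1ccccc1
F6 | step 7 | methyl 2-oxo-1-(phenylseleninyl)-6-(12-phenyldodecyl)cyclohex-4-ene-1-carboxylate | COC(=O)C1([Se](=O)c2ccccc2)C(=O)CC=CC1CCCCCCCCCCCCc1ccccc1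
F0 | step 8 | none | none
F7 | step 1 | 12-phenyldodecan-1-ol | OCCCCCCCCCCCCc1ccccc1
A1 | alternative 1 | 3-fluoroanisole | COc1cccc(F)c1
A2 | alternative 1 | 3-methoxybenzyne | COC1=CC=CC#C1
A3 | alternative 1 | 12-phenyldodecyllithium | [Li]CCCCCCCCCCCCc1ccccc1
A4 | alternative 1 | 2-methoxy-6-(12-phenyldodecyl)benzoic acid | COc1cccc(CCCCCCCCCCCCc2ccccc2)c1C(=O)O
A5 | alternative 2 | methyl 5-hydroxy-3,7-dioxo-19-phenylnonadecanoate | COC(=O)CC(=O)CC(O)CC(=O)CCCCCCCCCCCCc1ccccc1
A6 | alternative 2 | methyl 2-hydroxy-6-(12-phenyldodecyl)benzoate | COC(=O)c1c(O)cccc1CCCCCCCCCCCCc1ccccc1
A7 | alternative 3 | 1-methoxycyclohexa-1,3-diene | COC1=CC=CCC1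
A8 | alternative 3 | methyl 15-phenylpentadec-2-ynoate | COC(=O)C#CCCCCCCCCCCCCc1ccccc1
A9 | alternative 3 | methyl 2-methoxy-6-(12-phenyldodecyl)benzoate | COC(=O)c1c(OC)cccc1CCCCCCCCCCCCc1ccccc1
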